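Amounts first: Friday's flask holds 80.0 mM of Ptn, less than its 100 mM of Sbt, so Ptn is the limiting reagent, yet by 36 h the readings have slowed with 30.7 mM of Pdt, 38.4% of that Ptn.

| setting | Friday's | Wednesday's | Monday's |
|---|---|---|---|
| Sbt | 100 mM | 100 mM | 20.0 mM |
| Ptn | 80.0 mM | 80.0 mM | 16.0 mM |
| Ctl | 1.00 mM | 0.500 mM | 1.00 mM |
| time |  |  | 36 h |

- Friday's run (time / h: [Pdt] / mM): 5.1: 13.9; 10: 21.4; 15: 23.4; 21: 25.1; 26: 27.3; 31: 27.7; 36: 30.7
- Wednesday's run (time / h: [Pdt] / mM): 5.1: 9.0; 10: 14.6; 15: 17.2; 21: 20.8; 26: 21.2; 31: 22.0; 36: 23.3

(each reading ± 1 mM)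

- order of the initial rate in [Ctl], near the charge of the Friday's run, the rate being that where two percent of its Sbt are Pdt
- Pdt in the Monday's run at 36 h, as a share of the Sbt charged

- Overall: Sbt + Ptn -> Pdt, with Ctl as catalyst.
- Constant volume, constant temperature.
- "The second partner" is Ptn.
- An order is taken over about fifteen percent of the charge, up and down.

Follow one Ptn molecule, supposing it meets a fork. Each hour it has a forward chance of becoming Pdt and some chance of leaving another way, and the share reaching Pdt is the forward chance over the sum of the two. Friday's first reading gives a forward chance of 0.0341 h⁻¹, and the share 38.4%, taken as final, then puts the other chance at 0.0547 h⁻¹. Monday's flask has Friday's Ctl but 0.200 of its Sbt. Taking the forward chance as proportional to Sbt, it falls to 0.00681 h⁻¹. Multiplying the share at the fork by the fraction of molecules that have met either fate by 36 h, which is one minus the exponential of minus the summed chance times the time, gives 7.89% of Monday's Sbt.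

The weak link is the first reading, which is a chord across a bending curve. It already stands at 45.3% of Friday's last reading, so the summed chance is better read as 0.118 h⁻¹. Friday's forward chance becomes 0.0454 h⁻¹, and the leak, the chance per hour that a Ptn molecule goes elsewhere than to Pdt, becomes 0.0728 h⁻¹. Monday's forward chance is then 0.00907 h⁻¹, and this reckoning commits to 8.40%. For the order, Wednesday's flask, with half the Ctl of Friday's, reads 9.0 mM against 13.9 mM at that first time, which reads as an order of about 0.627 across that whole step in Ctl.

The forecast gives an order of 0.95 (0.7 to 1.1) and, for Monday's flask, 11% (7% to 24%), on the ground that “the whole curves superimpose when time is scaled by catalyst”. Both its values are higher than those reckoned here.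

The flask gives an order in Ctl of 0.60 near Friday's charge, and Pdt in Monday's flask at 36 h comes to 8.62% of its Sbt.

    2 Ctl ⇌ Ctl2, settled at all times (5280 M⁻¹)
    Ctl + Sbt + Ptn → Pdt + Ctl (1678 M⁻² h⁻¹)
    Ptn → X (0.06444 h⁻¹)

Where two percent of Friday's Sbt have turned, Friday's flask forms Pdt at 3.3 mM h⁻¹ and Wednesday's at 2.1 mM h⁻¹. Wednesday's last reading, 23.3 mM, held against the leak of 0.0728 h⁻¹, taken as the same in that flask, gives Wednesday's flask a forward chance of 0.0299 h⁻¹, which is 0.659 of Friday's 0.0454 h⁻¹.

The runs were generated by integration with made-up constants; noise was put on by code.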